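**Retrosynthetic overview**
1. Target 25 ⇐ 4-hydroxybenzoylation of the C4 alcohol 20; C4–OH ⇐ hydroxyl-directed reduction of ene-dione 19; C1–OAc ⇐ hydride reduction of bicyclic diketone 16 from the face opposite the angular methyl.
2. Seven-membered ring (formed second) ⇐ ring-closing metathesis of the two trans arms of cyclopentanone 14, then conjugation.
3. Key C7–C8 bond: 1,4-diketone 14 ⇐ ketone homoenolate (β-zincio ketone from cyclopropanol 11) + acid chloride 13; the quaternary C8a is set by cyclopropanation of silyl enol ether 9.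
4. 9 ⇐ alkoxide-directed vinyl 1,4-addition to hydroxy-enone 7 ⇐ enantioselective conjugate boration/oxidation and dehydrogenation of cyclopentenone 4.
5. Five-membered ring (formed first): 4 ⇐ Stetter reaction/aldol condensation of isobutyraldehyde 1 and 3-methylbut-3-en-2-one 2.

Assumption: the (R,R) enantiomer of QuinoxP* is taken to give the (3S) alcohol 6; if the sense is the opposite one, the (S,S) ligand is used and nothing else changes.

Azulene numbering is used for the bicyclic compounds: C1 (OAc), C3 (OH, isopropyl), C3a (ring-fusion H), C4 (aroyloxy), C6 (methyl), C7 (ketone), C8a (angular methyl).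

**Step 1**
Reactants: 1 2-methylpropanal (isobutyraldehyde); 2 3-methylbut-3-en-2-one
Product: 4 5-methyl-3-(propan-2-yl)cyclopent-2-en-1-one (racemic), via 3,6-dimethylheptane-2,5-dione 3 (not isolated)
Conditions: 3-benzyl-5-(2-hydroxyethyl)-4-methylthiazolium chloride (10 mol%), Et3N, EtOH, 80 °C; then 2 M NaOH, reflux
Reagents that add atoms: none
Why: Stetter reaction (the thiazolium-derived acyl anion of 1 adds to the unsubstituted β-carbon of 2) gives the 1,4-diketone, and intramolecular aldol condensation through the methyl ketone enolate is the only path to a conjugated cyclopentenone; the C5 centre stays racemic because step 3 erases it.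

**Step 2**
Reactants: 4 5-methyl-3-(propan-2-yl)cyclopent-2-en-1-one
Product: 6 (3S)-3-hydroxy-5-methyl-3-(propan-2-yl)cyclopentan-1-one (C5 epimer mixture), via tertiary boronate 5 (not isolated)
Conditions: CuPF6(MeCN)4 (10 mol%), (R,R)-QuinoxP* (12 mol%), LiOtBu (15 mol%), B2pin2, DMSO, rt; then NaBO3·4H2O, THF/H2O, 0 °C
Reagents that add atoms: bis(pinacolato)diboron, CC1(C)OB(OC1(C)C)B1OC(C)(C)C(C)(C)O1 (boron of 5 only); sodium perborate, [Na+].[O-]OB=O (oxygen of 6)
Why: Copper-catalysed enantioselective conjugate boration of a β,β-disubstituted cyclic enone sets the tertiary C–B centre under ligand control, and perborate oxidation replaces boron by OH with retention, fixing C3 as S.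

**Step 3**
Reactants: 6 (3S)-3-hydroxy-5-methyl-3-(propan-2-yl)cyclopentan-1-one
Product: 7 (4S)-4-hydroxy-2-methyl-4-(propan-2-yl)cyclopent-2-en-1-one
Conditions: IBX, 4-methoxypyridine N-oxide, DMSO, 25 °C
Reagents that add atoms: none
Why: IBX dehydrogenation of the ketone can only place the double bond toward the methyl-bearing carbon, because the other α-carbon adjoins the fully substituted carbinol, so both C5 epimers converge on one enantiomer.

**Step 4**
Reactants: 7 (4S)-4-hydroxy-2-methyl-4-(propan-2-yl)cyclopent-2-en-1-one; 8 vinylmagnesium bromide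
Product: 9 trimethyl{[(3S,4S)-3-ethenyl-2-methyl-4-(propan-2-yl)-4-(trimethylsilyloxy)cyclopent-1-en-1-yl]oxy}silane (vinyl cis to the silyloxy group)
Conditions: 8 (2.5 equiv), THF, −78 → −20 °C; then Me3SiCl, Et3N, −78 °C → rt
Reagents that add atoms: chlorotrimethylsilane, C[Si](C)(C)Cl
Why: Alkoxide-directed (ligand-assisted) 1,4-addition of the Grignard reagent: the magnesium alkoxide formed by the first equivalent delivers the vinyl group to C3 on its own face, which is also the face anti to the isopropyl group, and silylation traps the regiodefined enolate.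

**Step 5**
Reactants: 9 bis-silyl enol ether from step 4
Product: 11 (1S,3S,4S,5S)-4-ethenyl-5-methyl-3-(propan-2-yl)bicyclo[3.1.0]hexane-1,3-diol, via bis-silyl cyclopropane 10 (not isolated)
Conditions: Et2Zn, CH2I2, CH2Cl2, 0 °C; then K2CO3 (cat.), MeOH, 0 °C
Reagents that add atoms: diiodomethane, ICI
Why: Simmons–Smith cyclopropanation of the electron-rich silyl enol ether outpaces that of the vinyl group and occurs anti to the adjacent vinyl substituent, which fixes the future quaternary carbon (methyl cis and CH2 trans to vinyl); mild methanolysis frees the cyclopropanol.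

**Step 6 (key step)**
Reactants: 11 (1S,3S,4S,5S)-4-ethenyl-5-methyl-3-(propan-2-yl)bicyclo[3.1.0]hexane-1,3-diol; 12 2-methylbut-3-enoic acid (racemic)
Product: 14 (2S,3S,4S)-3-ethenyl-4-hydroxy-2-methyl-2-(3-methyl-2-oxopent-4-en-1-yl)-4-(propan-2-yl)cyclopentan-1-one (side-chain epimers), via 2-methylbut-3-enoyl chloride 13 (not isolated)
Conditions: 12, (COCl)2, cat. DMF, CH2Cl2 (gives 13); 11, Et2Zn (2.2 equiv), THF, 0 °C; Pd(PPh3)4 (5 mol%), 13, CO (1 atm), rt
Reagents that add atoms: oxalyl chloride, ClC(=O)C(Cl)=O (chlorine of 13 only)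
Why: Palladium-catalysed acylation of a cyclopropanol-derived zinc homoenolate: the zinc cyclopropoxide opens at its less substituted ring bond to a β-metallo ketone that has no β-hydrogen and couples with the acyl palladium species (CO suppresses decarbonylation), giving the 1,4-diketone with the quaternary centre untouched.

**Step 7**
Reactants: 14 1,4-diketone from step 6
Product: 16 (3S,3aS,8aS)-3-hydroxy-6,8a-dimethyl-3-(propan-2-yl)-2,3,3a,4,8,8a-hexahydroazulene-1,7-dione, via β,γ-unsaturated ketone 15 (not isolated)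
Conditions: second-generation Grubbs catalyst (5 mol%), CH2Cl2 (5 mM), 40 °C; then DBU, rt
Reagents that add atoms: none
Why: Ring-closing metathesis of the two monosubstituted vinyl groups closes the seven-membered ring on the trans arms, and DBU moves the double bond into conjugation, erasing the side-chain methyl stereocentre.

**Step 8**
Reactants: 16 bicyclic diketone from step 7
Product: 17 (1S,3S,3aS,8aS)-1,3-dihydroxy-6,8a-dimethyl-3-(propan-2-yl)-1,2,3,3a,4,8a-hexahydroazulen-7(8H)-one
Conditions: NaBH4, MeOH/CH2Cl2, −78 → −40 °C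
Reagents that add atoms: none
Why: Chemoselective borohydride reduction of the saturated cyclopentanone beside a conjugated enone (as with the Hajos–Parrish ketone), hydride arriving opposite the angular methyl so the new hydroxyl is cis to it (1S), as in 17-keto steroid reductions.

**Step 9**
Reactants: 17 diol from step 8
Product: 18 (1S,3S,3aS,8aS)-3-hydroxy-6,8a-dimethyl-7-oxo-3-(propan-2-yl)-1,2,3,3a,4,7,8,8a-octahydroazulen-1-yl acetate
Conditions: Ac2O, pyridine, DMAP (cat.), CH2Cl2, 0 °C → rt
Reagents that add atoms: acetic anhydride, CC(=O)OC(C)=O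
Why: Acetylation of the secondary alcohol; the tertiary alcohol does not react under these conditions.

**Step 10**
Reactants: 18 acetate from step 9
Product: 19 (1S,3S,3aS,8aS)-3-hydroxy-6,8a-dimethyl-4,7-dioxo-3-(propan-2-yl)-1,2,3,3a,4,7,8,8a-octahydroazulen-1-yl acetate
Conditions: Rh2(cap)4 (cap = caprolactamate, 1 mol%), 70% aq. t-BuOOH, ClCH2CH2Cl, 40 °C
Reagents that add atoms: tert-butyl hydroperoxide, CC(C)(C)OO
Why: Dirhodium-catalysed allylic oxidation converts the γ-methylene of the enone into a ketone under neutral conditions, which spare the β-hydroxy ketone and the C3a centre (shielded by two quaternary neighbours and already in its preferred arrangement anti to the isopropyl group).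

**Step 11**
Reactants: 19 ene-dione from step 10
Product: 20 (1S,3S,3aR,4R,8aS)-3,4-dihydroxy-6,8a-dimethyl-7-oxo-3-(propan-2-yl)-1,2,3,3a,4,7,8,8a-octahydroazulen-1-yl acetate
Conditions: Me4NBH(OAc)3, MeCN/AcOH, −30 → 0 °C
Reagents that add atoms: none
Why: Evans–Saksena hydroxyl-directed reduction: the tertiary C3 hydroxyl binds the triacetoxyborohydride and delivers hydride to the C4 ketone on its own face, giving the anti 1,3-diol (4R), while the C7 carbonyl has no directing hydroxyl and is untouched.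

**Step 12**
Reactants: 20 diol acetate from step 11; 21 4-hydroxybenzoic acid
Product: 25 (1S,3S,3aR,4R,8aS)-1-(acetyloxy)-3-hydroxy-6,8a-dimethyl-7-oxo-3-(propan-2-yl)-1,2,3,3a,4,7,8,8a-octahydroazulen-4-yl 4-hydroxybenzoate (target), via bis-silyl benzoate 22 (not isolated), via silyloxybenzoyl chloride 23 (not isolated), via silyl-protected ester 24 (not isolated)
Conditions: 21, (Me3Si)2NH, CH2Cl2, reflux; (COCl)2, cat. DMF, 0 °C → rt (gives 23); 20, pyridine, DMAP, CH2Cl2, rt; then citric acid, MeOH/H2O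
Reagents that add atoms: hexamethyldisilazane, C[Si](C)(C)N[Si](C)(C)C (silicon of 22–24 only); oxalyl chloride, ClC(=O)C(Cl)=O (chlorine of 23 only)
Why: Transient silylation lets the acid chloride of 21 be made (silyl ester to acid chloride) and used in a DMAP-catalysed esterification of the only secondary alcohol; the aryl silyl ether falls off in the mildly acidic work-up and no stereocentre is touched.

**Compound list**
1 | 2-methylpropanal (isobutyraldehyde) | CC(C)C=O | starting material
2 | 3-methylbut-3-en-2-one | CC(=O)C(C)=C | starting material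
3 | 3,6-dimethylheptane-2,5-dione (racemic, not isolated) | CC(=O)C(C)CC(=O)C(C)C | intermediate
4 | 5-methyl-3-(propan-2-yl)cyclopent-2-en-1-one (racemic) | CC1CC(C(C)C)=CC1=O | intermediate
5 | (3R)-5-methyl-3-(propan-2-yl)-3-(4,4,5,5-tetramethyl-1,3,2-dioxaborolan-2-yl)cyclopentan-1-one (C5 epimers, not isolated) | O=C1C[C@](B2OC(C)(C)C(C)(C)O2)(C(C)C)CC1C | intermediate
6 | (3S)-3-hydroxy-5-methyl-3-(propan-2-yl)cyclopentan-1-one (C5 epimers) | O=C1C[C@](O)(C(C)C)CC1C | intermediate
7 | (4S)-4-hydroxy-2-methyl-4-(propan-2-yl)cyclopent-2-en-1-one | CC1=C[C@@](O)(C(C)C)CC1=O | intermediate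
8 | vinylmagnesium bromide | C=C[Mg]Br | starting material
9 | trimethyl{[(3S,4S)-3-ethenyl-2-methyl-4-(propan-2-yl)-4-(trimethylsilyloxy)cyclopent-1-en-1-yl]oxy}silane | CC(C)[C@@]1(O[Si](C)(C)C)CC(O[Si](C)(C)C)=C(C)[C@@H]1C=C | intermediate
10 | bis(trimethylsilyl) ether of 11 (not isolated) | C[Si](C)(C)O[C@@]12C[C@](O[Si](C)(C)C)(C(C)C)[C@@H](C=C)[C@]1(C)C2 | intermediate
11 | (1S,3S,4S,5S)-4-ethenyl-5-methyl-3-(propan-2-yl)bicyclo[3.1.0]hexane-1,3-diol | O[C@@]12C[C@](O)(C(C)C)[C@@H](C=C)[C@]1(C)C2 | intermediate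
12 | 2-methylbut-3-enoic acid (racemic) | C=CC(C)C(=O)O | starting material
13 | 2-methylbut-3-enoyl chloride (not isolated) | C=CC(C)C(Cl)=O | intermediate
14 | (2S,3S,4S)-3-ethenyl-4-hydroxy-2-methyl-2-(3-methyl-2-oxopent-4-en-1-yl)-4-(propan-2-yl)cyclopentan-1-one (side-chain epimers) | O=C1C[C@](O)(C(C)C)[C@@H](C=C)[C@]1(C)CC(=O)C(C)C=C | intermediate
15 | (3S,3aS,8aS)-3-hydroxy-6,8a-dimethyl-3-(propan-2-yl)-2,3,3a,6,8,8a-hexahydroazulene-1,7-dione (C6 epimers, not isolated) | O=C1C[C@](O)(C(C)C)[C@H]2C=CC(C)C(=O)C[C@]12C | intermediate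
16 | (3S,3aS,8aS)-3-hydroxy-6,8a-dimethyl-3-(propan-2-yl)-2,3,3a,4,8,8a-hexahydroazulene-1,7-dione | O=C1C[C@](O)(C(C)C)[C@H]2CC=C(C)C(=O)C[C@]12C | intermediate
17 | (1S,3S,3aS,8aS)-1,3-dihydroxy-6,8a-dimethyl-3-(propan-2-yl)-1,2,3,3a,4,8a-hexahydroazulen-7(8H)-one | O[C@H]1C[C@](O)(C(C)C)[C@H]2CC=C(C)C(=O)C[C@]12C | intermediate
18 | (1S,3S,3aS,8aS)-3-hydroxy-6,8a-dimethyl-7-oxo-3-(propan-2-yl)-1,2,3,3a,4,7,8,8a-octahydroazulen-1-yl acetate | CC(=O)O[C@H]1C[C@](O)(C(C)C)[C@H]2CC=C(C)C(=O)C[C@]12C | intermediate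
19 | (1S,3S,3aS,8aS)-3-hydroxy-6,8a-dimethyl-4,7-dioxo-3-(propan-2-yl)-1,2,3,3a,4,7,8,8a-octahydroazulen-1-yl acetate | CC(=O)O[C@H]1C[C@](O)(C(C)C)[C@H]2C(=O)C=C(C)C(=O)C[C@]12C | intermediate
20 | (1S,3S,3aR,4R,8aS)-3,4-dihydroxy-6,8a-dimethyl-7-oxo-3-(propan-2-yl)-1,2,3,3a,4,7,8,8a-octahydroazulen-1-yl acetate | CC(=O)O[C@H]1C[C@](O)(C(C)C)[C@H]2[C@H](O)C=C(C)C(=O)C[C@]12C | intermediate
21 | 4-hydroxybenzoic acid | OC(=O)c1ccc(O)cc1 | starting material
22 | trimethylsilyl 4-(trimethylsilyloxy)benzoate (not isolated) | C[Si](C)(C)OC(=O)c1ccc(O[Si](C)(C)C)cc1 | intermediate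
23 | 4-(trimethylsilyloxy)benzoyl chloride (not isolated) | C[Si](C)(C)Oc1ccc(cc1)C(Cl)=O | intermediate
24 | aryl O-trimethylsilyl ether of 25 (not isolated) | CC(=O)O[C@H]1C[C@](O)(C(C)C)[C@H]2[C@H](OC(=O)c3ccc(O[Si](C)(C)C)cc3)C=C(C)C(=O)C[C@]12C | intermediate
25 | (1S,3S,3aR,4R,8aS)-1-(acetyloxy)-3-hydroxy-6,8a-dimethyl-7-oxo-3-(propan-2-yl)-1,2,3,3a,4,7,8,8a-octahydroazulen-4-yl 4-hydroxybenzoate | CC(=O)O[C@H]1C[C@](O)(C(C)C)[C@H]2[C@H](OC(=O)c3ccc(O)cc3)C=C(C)C(=O)C[C@]12C | target

**Totals**
Total steps: 12. Longest linear sequence: 12 (1 and 2 to 25).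

**Steps most likely to fail, each with one fallback**

Step 4 (1,2-addition of the Grignard reagent may compete with the directed 1,4-addition). The fallback sets out from 7: potassium vinyltrifluoroborate and [Rh(cod)OH]2 in dioxane/H2O (hydroxyl-directed rhodium-catalysed conjugate addition) give the ketone (3S,4S)-3-ethenyl-4-hydroxy-2-methyl-4-(propan-2-yl)cyclopentan-1-one F1. Me3SiCl/NaI/Et3N in MeCN then forms the more substituted silyl enol ether and silylates the alcohol, and the route is rejoined at 9.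

Step 6 (O-acylation of the zinc alkoxides or decarbonylation of the β,γ-unsaturated acyl palladium species may win). The fallback sets out from 9 and reverses the polarity at the other carbon. Acid 12 and MeLi (2 equiv) give 3-methylpent-4-en-2-one F2, and LDA/Me3SiCl gives its kinetic enol silane trimethyl[(3-methylpenta-1,4-dien-2-yl)oxy]silane F3. Oxidation of 9 with (NH4)2Ce(NO3)6/NaHCO3 in MeCN at −40 °C in the presence of excess F3 generates the α-keto radical, which adds anti to the vinyl group onto the terminal CH2 of F3. Dilute acid work-up rejoins the route at 14.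

Step 10 (the β-hydroxy ene-dione may dehydrate, or the allylic methyl may be oxidised). The fallback sets out from 18: Me3SiOTf/Et3N give the bis-silyl dienol ether (1S,3S,3aS,8aS)-6,8a-dimethyl-3-(propan-2-yl)-3,7-bis(trimethylsilyloxy)-1,2,3,3a,8,8a-hexahydroazulen-1-yl acetate F4. Dimethyldioxirane followed by citric acid in MeOH (vinylogous Rubottom oxidation) gives the 4-hydroxy enone (1S,3S,3aR,8aS)-3,4-dihydroxy-6,8a-dimethyl-7-oxo-3-(propan-2-yl)-1,2,3,3a,4,7,8,8a-octahydroazulen-1-yl acetate F5 as a C4 epimer mixture. Dess–Martin oxidation rejoins the route at 19.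

**Further compounds**
F1 | step 4 | (3S,4S)-3-ethenyl-4-hydroxy-2-methyl-4-(propan-2-yl)cyclopentan-1-one (C2 epimers) | O=C1C[C@](O)(C(C)C)[C@@H](C=C)C1C
F2 | step 6 | 3-methylpent-4-en-2-one | CC(=O)C(C)C=C
F3 | step 6 | trimethyl[(3-methylpenta-1,4-dien-2-yl)oxy]silane | C=C(O[Si](C)(C)C)C(C)C=C
F4 | step 10 | (1S,3S,3aS,8aS)-6,8a-dimethyl-3-(propan-2-yl)-3,7-bis(trimethylsilyloxy)-1,2,3,3a,8,8a-hexahydroazulen-1-yl acetate | CC(=O)O[C@H]1C[C@](O[Si](C)(C)C)(C(C)C)[C@H]2C=CC(C)=C(O[Si](C)(C)C)C[C@]12C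
F5 | step 10 | (1S,3S,3aR,8aS)-3,4-dihydroxy-6,8a-dimethyl-7-oxo-3-(propan-2-yl)-1,2,3,3a,4,7,8,8a-octahydroazulen-1-yl acetate (C4 epimers) | CC(=O)O[C@H]1C[C@](O)(C(C)C)[C@H]2C(O)C=C(C)C(=O)C[C@]12C
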